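Links are the wanted product here, and two chemists dispute whether the way the second end groups go in changes how many links a flask makes.

| flask | first end groups | second end groups | remark | time |
|---|---|---|---|---|
| ochre | 0.050 M | 0.90 equiv | run made earlier |  |
| teal | 0.070 M | 0.90 equiv | run made earlier |  |
| red | 0.11 M | 0.90 equiv | run made earlier |  |
| green | 0.050 M | 1.4 equiv | run made earlier |  |
| birch | 0.050 M | 0.900 equiv (fed, over 2.5 min) | all else is in the flask from the start; the feed brings no volume worth counting | 6.0 min |
| maple | 0.050 M | 0.900 equiv | everything together at the start | 6.0 min |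
| oak | 0.050 M (fed, over 2.5 min) | 0.900 equiv | all else is in the flask from the start; the feed brings no volume worth counting | 6.0 min |
| larch | 0.050 M | 0.900 equiv (in portions, 2, over 2.5 min) | first portion at the start, last at 2.5 min | 6.0 min |

| run | time / min | links / % | first end groups / % |
|---|---|---|---|
| ochre | 1.00 | 13.2 | 60.8 |
| ochre | 2.00 | 17.8 | 40.2 |
| ochre | 3.00 | 19.5 | 27.1 |
| ochre | 4.00 | 18.7 | 19.3 |
| ochre | 5.00 | 18.6 | 15.4 |
| ochre | 6.00 | 19.6 | 13.5 |
| teal | 1.00 | 18.1 | 57.6 |
| teal | 2.00 | 22.3 | 37.5 |
| teal | 3.00 | 23.5 | 24.7 |
| teal | 4.00 | 24.8 | 18.2 |
| teal | 5.00 | 23.3 | 14.6 |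
| teal | 6.00 | 23.6 | 13.2 |
| red | 0.500 | 17.2 | 68.9 |
| red | 0.833 | 22.3 | 55.8 |
| red | 1.33 | 27.4 | 43.3 |
| red | 2.00 | 29.1 | 32.3 |
| red | 4.00 | 32.0 | 15.4 |
| red | 6.00 | 31.9 | 12.5 |
| green | 0.500 | 14.2 | 72.6 |
| green | 0.833 | 18.7 | 59.5 |
| green | 1.50 | 24.9 | 41.1 |
| green | 3.00 | 31.7 | 20.6 |
| green | 6.00 | 35.2 | 6.6 |

(scatter of a reading: 0.5 percentage points)

- the analysis behind the earlier runs scatters by 0.5 percentage points, standard deviation

1. the flask that comes out highest in amount of links, in percent of the first end groups charged, or "all alike" when all lie within 1.5 percentage points (birch / maple / oak / larch / all alike)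
2. links at the end, in percent of the first end groups charged, birch
3. links at the end, in percent of the first end groups charged, maple
4. links at the end, in percent of the first end groups charged, oak
5. links at the end, in percent of the first end groups charged, larch

The counter argues from charges. In the ochre run first end groups fall toward the 10.0% that one-for-one use of 0.90 equiv leaves, and the four flasks have equal charges, so each should end near ochre's last reading of 19.6%, alike.

I compare rates at one moment. In the red run at 0.500 min, links are 55.3% of the first end groups lost, at a midway [second end groups] of 0.0819 M. Taking this instantaneous selectivity as [second end groups]/([second end groups] + H) gives 0.0662 M, the parity concentration: the [second end groups] at which links take as much as the rest of the loss.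

The share drifts down as [second end groups] falls. Summed over a charge C used up in one go, links equal C minus H·ln(one plus C/H). For maple that is 21.3%. Oak starts from the same [second end groups], so I give it maple's figure.

At ochre's first-minute constant 0.498 min⁻¹, the first portion in larch is used in about 1.20 min, less than the 2.5 min before the last portion, so for an estimate I take the sum twice on the smaller C: 12.5%.

In birch the feed of 0.0180 M min⁻¹ is below the early demand of 0.0249 M min⁻¹ at that same constant. At that constant, 0.00941 M of second end groups stands when the feed ends. The share there is 12.5%, rising from zero and falling back, with a mean of 6.25%, so I expect 5.60% links.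

The forecast names maple, with 10% for birch, 19.3% for maple, 19% for oak and 11.3% for larch, holding that “Links don't track that loss”.

The flasks give birch 6.14%, maple 18.8%, oak 16.4% and larch 11.5%, so maple stands highest. Oak came 2.4 percentage points below maple, where I had them level. The counter holds for first end groups: at 60.0 min they stand at 10.0% in birch, 10.0% in maple, 10.0% in oak and 10.0% in larch.

    second end groups → decomposition product (k = 2.13 × 10⁻⁶ s⁻¹)
    first end groups + second end groups → rings, rate k2*[first end groups] as long as [second end groups] is above zero (k = 0.00560 s⁻¹)
    first end groups + second end groups → links (k = 0.0886 L mol⁻¹ s⁻¹)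
    second end groups ⇌ dormant form (K = 0.491, k = 0.00293 s⁻¹)

A neighbouring flask repeats maple with 0.12 M of first end groups, equivalents held. Its C is 0.108 M, above H, so its share starts at 62.0%, against 40.5% for maple. The sum gives 36.6% links. That flask ends with 12.6% of its first end groups left and 33.3% links.

The readings were computed for substances that don't exist; scatter was added.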